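**Retrosynthetic overview**
- The target is a 2,4,6-trihydroxyphenyl ketone whose C1–C20 acyl chain has Z-alkenes at C5=C6, C8=C9, C11=C12 and C14=C15, an (R)-carbinol at C17 and a C18–C20 propyl end. This chain is eicosapentaenoic acid (1) with water added across its fifth Z-alkene, C17=C18 (O on C17, H on C18).
- Key disconnection: the C17–O and C18–H bonds, made by enzymatic hydration of free acid 1 to hydroxy acid 2; this sets the only stereocentre.
- Second disconnection: the C1–aryl bond, made by adding ortho-lithiated tris(methoxymethyl)-protected phloroglucinol to the Weinreb amide of the C17-silylated chain.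
- No ring is formed; the benzene ring is bought as phloroglucinol. One mild acid step at the end removes the three MOM ethers and the silyl ether.

Key step: step 1

Assumption: a hydratase variant with the selectivity required in step 1 is obtained by homologue screening and directed evolution before scale-up; all polyene intermediates are handled under argon in degassed solvents with a trace of BHT.

**Step 1**
Reactants: 1 eicosapentaenoic acid, (5Z,8Z,11Z,14Z,17Z)-icosa-5,8,11,14,17-pentaenoic acid
Product: 2 (5Z,8Z,11Z,14Z,17R)-17-hydroxyicosa-5,8,11,14-tetraenoic acid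
Conditions: ω-3-selective FAD-dependent fatty acid hydratase variant (E. coli whole cells or lysate), FAD, KH2PO4/K2HPO4 buffer pH 6.5, 2% EtOH, N2, 28 °C; then pH 4, EtOAc extraction
Reagents that add atoms: water, O
Why: Proposed new method: FAD-dependent fatty acid hydratases hold a free fatty acid by its carboxylate and add water anti across the one Z-alkene lying at the catalytic pair, an active-site acid (tyrosine) protonating one alkene carbon while a glutamate-activated water attacks the other and the flavin plays a structural, non-redox part; the closest known reactions are the hydrations of oleic acid at C9=C10 and of linoleic acid at C12=C13, and here the same mechanism is asked to act at C17=C18 of 1 with protonation at C18 and C–O formation at C17. No ring closes. The single new stereocentre, C17, should be set R by the enzyme, which presents only one face of the bound alkene to the activated water. The step needs site selectivity among five near-identical Z-alkenes, placement of oxygen on the carboxyl-side carbon C17 (the reverse of the wild-type enzymes, which hydroxylate the alkene carbon farther from the carboxylate) and face selectivity; the substrate offers only the fixed distance from the C1 carboxylate to the alkene and the short ethyl tail beyond C18, so all three must come from a variant whose substrate channel is reshaped by screening and directed evolution, read out by LC–MS against the 15-, 17- and 18-hydroxy acids. The four other Z-alkenes should never reach the catalytic pair and so keep position and geometry, and in water the equilibrium lies towards the alcohol.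

**Step 2**
Reactants: 2 (5Z,8Z,11Z,14Z,17R)-17-hydroxyicosa-5,8,11,14-tetraenoic acid
Product: 3 (5Z,8Z,11Z,14Z,17R)-17-hydroxy-N-methoxy-N-methylicosa-5,8,11,14-tetraenamide
Conditions: MeNHOMe·HCl, EDC·HCl, HOBt (cat.), N-methylmorpholine, CH2Cl2, 0 °C → rt
Reagents that add atoms: N,O-dimethylhydroxylamine hydrochloride, CNOC.Cl
Why: Carbodiimide/HOBt amide coupling should acylate the amine nitrogen far faster than the remote secondary C17 hydroxyl, and the near-neutral conditions leave the skipped Z-tetraene and C17 untouched; forming the amide before silylation avoids a silyl ester.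

**Step 3**
Reactants: 3 (5Z,8Z,11Z,14Z,17R)-17-hydroxy-N-methoxy-N-methylicosa-5,8,11,14-tetraenamide
Product: 4 (5Z,8Z,11Z,14Z,17R)-17-[(tert-butyldimethylsilyl)oxy]-N-methoxy-N-methylicosa-5,8,11,14-tetraenamide
Conditions: TBSCl, imidazole, DMF, rt
Reagents that add atoms: tert-butyldimethylsilyl chloride, CC(C)(C)[Si](C)(C)Cl
Why: Imidazole-promoted O-silylation of the secondary alcohol removes the only acidic proton before the organolithium step; the C17–O bond is not touched, so the R configuration is kept.

**Step 4**
Reactants: 5 phloroglucinol (benzene-1,3,5-triol, anhydrous)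
Product: 6 1,3,5-tris(methoxymethoxy)benzene
Conditions: MOMCl (3.6 equiv), i-Pr2NEt, DMF, 0 °C → rt
Reagents that add atoms: chloromethyl methyl ether, COCCl
Why: Williamson-type O-alkylation with the hard oxocarbenium-like electrophile MOMCl should favour the tris-ether over C-alkylation of the ring and installs three ortho-directing groups that are removable by mild acid.

**Step 5**
Reactants: 6 1,3,5-tris(methoxymethoxy)benzene; 4 (5Z,8Z,11Z,14Z,17R)-17-[(tert-butyldimethylsilyl)oxy]-N-methoxy-N-methylicosa-5,8,11,14-tetraenamide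
Product: 9 (5Z,8Z,11Z,14Z,17R)-17-[(tert-butyldimethylsilyl)oxy]-1-[2,4,6-tris(methoxymethoxy)phenyl]icosa-5,8,11,14-tetraen-1-one, via aryllithium 7 (not isolated), via lithium hemiaminal adduct 8 (not isolated)
Conditions: 6 (2.4 equiv), n-BuLi (2.2 equiv), THF, 0 °C, 1 h; then 4, −78 → 0 °C; sat. aq. NH4Cl
Reagents that add atoms: none
Why: Directed ortho-metalation at the ring position flanked by two MOM ethers gives 7, whose addition to the amide (Weinreb ketone synthesis) should stop at the chelated tetrahedral adduct 8 so that the ketone appears only on quench; keeping 6 in excess over n-BuLi leaves no alkyllithium to attack the amide or the bis-allylic CH2 groups.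

**Step 6**
Reactants: 9 (5Z,8Z,11Z,14Z,17R)-17-[(tert-butyldimethylsilyl)oxy]-1-[2,4,6-tris(methoxymethoxy)phenyl]icosa-5,8,11,14-tetraen-1-one
Product: 10 (5Z,8Z,11Z,14Z,17R)-17-hydroxy-1-(2,4,6-trihydroxyphenyl)icosa-5,8,11,14-tetraen-1-one (CNP0202243.2)
Conditions: HCl (ca. 1 M in MeOH), degassed, Ar, 23 → 40 °C; then water, EtOAc extraction
Reagents that add atoms: none
Why: Acid-catalysed methanolysis should cleave the three aryl MOM acetals and the secondary TBS ether in one operation, methanol trapping the methoxymethyl cation as dimethoxymethane before it can alkylate the electron-rich ring; skipped Z-polyenes tolerate methanolic HCl (the usual medium for transesterifying polyunsaturated lipids) and the homoallylic C17 carbinol does not ionise, so alkene geometry and the R configuration should be kept.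

**Compound list**
1 | eicosapentaenoic acid, (5Z,8Z,11Z,14Z,17Z)-icosa-5,8,11,14,17-pentaenoic acid | CC/C=C\C/C=C\C/C=C\C/C=C\C/C=C\CCCC(=O)O | starting material
2 | (5Z,8Z,11Z,14Z,17R)-17-hydroxyicosa-5,8,11,14-tetraenoic acid | CCC[C@@H](O)C/C=C\C/C=C\C/C=C\C/C=C\CCCC(=O)O | intermediate
3 | (5Z,8Z,11Z,14Z,17R)-17-hydroxy-N-methoxy-N-methylicosa-5,8,11,14-tetraenamide | CCC[C@@H](O)C/C=C\C/C=C\C/C=C\C/C=C\CCCC(=O)N(C)OC | intermediate
4 | (5Z,8Z,11Z,14Z,17R)-17-[(tert-butyldimethylsilyl)oxy]-N-methoxy-N-methylicosa-5,8,11,14-tetraenamide | CCC[C@@H](O[Si](C)(C)C(C)(C)C)C/C=C\C/C=C\C/C=C\C/C=C\CCCC(=O)N(C)OC | intermediate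
5 | phloroglucinol (benzene-1,3,5-triol) | Oc1cc(O)cc(O)c1 | starting material
6 | 1,3,5-tris(methoxymethoxy)benzene | COCOc1cc(OCOC)cc(OCOC)c1 | intermediate
7 | 2,4,6-tris(methoxymethoxy)phenyllithium (not isolated) | [Li]c1c(OCOC)cc(OCOC)cc1OCOC | intermediate
8 | lithium (5Z,8Z,11Z,14Z,17R)-17-[(tert-butyldimethylsilyl)oxy]-1-[methoxy(methyl)amino]-1-[2,4,6-tris(methoxymethoxy)phenyl]icosa-5,8,11,14-tetraen-1-olate, C1 unassigned (not isolated) | CCC[C@@H](O[Si](C)(C)C(C)(C)C)C/C=C\C/C=C\C/C=C\C/C=C\CCCC(O[Li])(N(C)OC)c1c(OCOC)cc(OCOC)cc1OCOC | intermediate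
9 | (5Z,8Z,11Z,14Z,17R)-17-[(tert-butyldimethylsilyl)oxy]-1-[2,4,6-tris(methoxymethoxy)phenyl]icosa-5,8,11,14-tetraen-1-one | CCC[C@@H](O[Si](C)(C)C(C)(C)C)C/C=C\C/C=C\C/C=C\C/C=C\CCCC(=O)c1c(OCOC)cc(OCOC)cc1OCOC | intermediate
10 | (5Z,8Z,11Z,14Z,17R)-17-hydroxy-1-(2,4,6-trihydroxyphenyl)icosa-5,8,11,14-tetraen-1-one | CCC[C@@H](O)C/C=C\C/C=C\C/C=C\C/C=C\CCCC(=O)c1c(O)cc(O)cc1O | target

**Total step count:** 6
**Longest linear sequence:** 5 steps (steps 1, 2, 3, 5, 6); the arene branch (steps 4, 5, 6) is 3 steps.

**Steps most likely to fail**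

1. Step 1 (proposed new method). The enzyme may not turn over at the ω-3 alkene, may hydrate another alkene, may place the oxygen on C18, or may give poor face selectivity; the polyene may also autoxidise during a long incubation. The fallback sets out from 1 and comes back at 2 by known chemistry. Acid 1 is epoxidised with a cytochrome P450 monooxygenase (panel hit for the (2S,3R)-oxirane; NADPH recycled with glucose and glucose dehydrogenase, air, buffer pH 7.4, 25 °C); this kind of enzyme is known to epoxidise the ω-3 alkene of 1 and the hit should give (5Z,8Z,11Z,14Z)-16-[(2S,3R)-3-ethyloxiran-2-yl]hexadeca-5,8,11,14-tetraenoic acid F1. Reductive opening with excess LiBHEt3 in THF at 0 °C, which does not reduce the lithium carboxylate, delivers hydride to C18 or C17. Attack at C18 gives 2: the C17–O bond is never broken, and the 17S descriptor of the oxirane becomes 17R only because C16 outranks C18 once C18 is a CH2. Attack at C17 gives the regioisomer (5Z,8Z,11Z,14Z,18R)-18-hydroxyicosa-5,8,11,14-tetraenoic acid F2, which is removed by chromatography. Little regiocontrol is expected, so this fallback costs material but not stereochemical integrity.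

2. Step 5. The 2,6-disubstituted aryllithium may add sluggishly, enolise the amide, or abstract a bis-allylic proton. The fallback sets out from 4 and comes back at 9. Amide 4 is reduced with i-Bu2AlH (THF, −78 °C) to (5Z,8Z,11Z,14Z,17R)-17-[(tert-butyldimethylsilyl)oxy]icosa-5,8,11,14-tetraenal F3. The less hindered aldehyde takes up aryllithium 7 at −78 °C to give the benzylic carbinol (5Z,8Z,11Z,14Z,17R)-17-[(tert-butyldimethylsilyl)oxy]-1-[2,4,6-tris(methoxymethoxy)phenyl]icosa-5,8,11,14-tetraen-1-ol F4, whose C1 configuration is irrelevant. Oxidation with Dess–Martin periodinane buffered with NaHCO3 in CH2Cl2 gives ketone 9.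

3. Step 6. Formaldehyde equivalents released from the MOM groups may alkylate the free phloroglucinol ring, and acid or air may cause alkene migration or autoxidation during the longer time needed for the para MOM ether. The fallback replaces acid-labile phenol protection by allyl ethers removed under neutral palladium catalysis; it sets out from 5 (with amide 4) and comes back at 10. Phloroglucinol 5 is O-allylated (allyl bromide, K2CO3, DMF) to 1,3,5-tris(prop-2-enyloxy)benzene F5. Ring bromination with NBS (CH2Cl2, −78 → 0 °C) gives 2-bromo-1,3,5-tris(prop-2-enyloxy)benzene F6. Bromine–lithium exchange with n-BuLi in THF at −78 °C gives 2,4,6-tris(prop-2-enyloxy)phenyllithium F7, which adds to 4 through the lithium hemiaminal adduct F8 to give the tris(allyl) silyl ketone F9. Bu4NF buffered with AcOH in THF removes the silyl group to give the 17-hydroxy tris(allyl) ketone F10. Pd(PPh3)4 (zerovalent palladium) with excess morpholine in THF at rt transfers the three allyl groups to the amine and gives 10.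

**Further compounds**
F1 | step 1 | (5Z,8Z,11Z,14Z)-16-[(2S,3R)-3-ethyloxiran-2-yl]hexadeca-5,8,11,14-tetraenoic acid | CC[C@H]1O[C@H]1C/C=C\C/C=C\C/C=C\C/C=C\CCCC(=O)O
F2 | step 1 | (5Z,8Z,11Z,14Z,18R)-18-hydroxyicosa-5,8,11,14-tetraenoic acid | CC[C@@H](O)CC/C=C\C/C=C\C/C=C\C/C=C\CCCC(=O)O
F3 | step 5 | (5Z,8Z,11Z,14Z,17R)-17-[(tert-butyldimethylsilyl)oxy]icosa-5,8,11,14-tetraenal | CCC[C@@H](O[Si](C)(C)C(C)(C)C)C/C=C\C/C=C\C/C=C\C/C=C\CCCC=O
F4 | step 5 | (5Z,8Z,11Z,14Z,17R)-17-[(tert-butyldimethylsilyl)oxy]-1-[2,4,6-tris(methoxymethoxy)phenyl]icosa-5,8,11,14-tetraen-1-ol, C1 epimers | CCC[C@@H](O[Si](C)(C)C(C)(C)C)C/C=C\C/C=C\C/C=C\C/C=C\CCCC(O)c1c(OCOC)cc(OCOC)cc1OCOC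
F5 | step 6 | 1,3,5-tris(prop-2-enyloxy)benzene | C=CCOc1cc(OCC=C)cc(OCC=C)c1
F6 | step 6 | 2-bromo-1,3,5-tris(prop-2-enyloxy)benzene | C=CCOc1cc(OCC=C)c(Br)c(OCC=C)c1
F7 | step 6 | 2,4,6-tris(prop-2-enyloxy)phenyllithium | [Li]c1c(OCC=C)cc(OCC=C)cc1OCC=C
F8 | step 6 | lithium (5Z,8Z,11Z,14Z,17R)-17-[(tert-butyldimethylsilyl)oxy]-1-[methoxy(methyl)amino]-1-[2,4,6-tris(prop-2-enyloxy)phenyl]icosa-5,8,11,14-tetraen-1-olate | CCC[C@@H](O[Si](C)(C)C(C)(C)C)C/C=C\C/C=C\C/C=C\C/C=C\CCCC(O[Li])(N(C)OC)c1c(OCC=C)cc(OCC=C)cc1OCC=C
F9 | step 6 | (5Z,8Z,11Z,14Z,17R)-17-[(tert-butyldimethylsilyl)oxy]-1-[2,4,6-tris(prop-2-enyloxy)phenyl]icosa-5,8,11,14-tetraen-1-one | CCC[C@@H](O[Si](C)(C)C(C)(C)C)C/C=C\C/C=C\C/C=C\C/C=C\CCCC(=O)c1c(OCC=C)cc(OCC=C)cc1OCC=C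
F10 | step 6 | (5Z,8Z,11Z,14Z,17R)-17-hydroxy-1-[2,4,6-tris(prop-2-enyloxy)phenyl]icosa-5,8,11,14-tetraen-1-one | CCC[C@@H](O)C/C=C\C/C=C\C/C=C\C/C=C\CCCC(=O)c1c(OCC=C)cc(OCC=C)cc1OCC=C
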